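**Strategy.** Ring A carries O1 (on C8a) and the free 6-OH (on C6) para to each other, so it is a masked p-benzoquinone. The route rests on a [3+3] disconnection of ring C at C4–C4a and O1–C2. Methoxy-1,4-benzoquinone is joined to 3-methoxy-2-(2,4,5-trimethoxyphenyl)acrolein, a C3 unit that already holds the C3–C1' bond. In one redox-neutral photochemical operation the formyl carbon adds as an acyl radical to quinone C5 and the quinone aromatises. The new ortho-hydroxyl then closes the pyranone with loss of methanol, and the second quinone oxygen emerges as the unprotected 6-OH beside 7-OMe. No protecting group is needed.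

Key step: step 4

Assumption: the target has no stereocentre and the C3–C1' axis rotates freely, so "single enantiomer" places no demand on the route; 2-methoxy-1,4-benzoquinone is taken as a catalogue chemical.

Step 1
Reactants: 1 2,4,5-trimethoxybenzaldehyde
Product: 2 1,2,4-trimethoxy-5-(2-methoxyethenyl)benzene (E/Z mixture)
Conditions: MeOCH2PPh3Cl, KOtBu, THF, 0 °C to rt
Reagents that add atoms: (methoxymethyl)triphenylphosphonium chloride, COC[P+](c1ccccc1)(c1ccccc1)c1ccccc1.[Cl-]
Why: Wittig methoxymethylenation of a non-enolisable aromatic aldehyde with a non-stabilised ylide is reliable, and the E/Z mixture does not matter because both alkene carbons become sp3 in step 2.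

Step 2
Reactants: 2 1,2,4-trimethoxy-5-(2-methoxyethenyl)benzene
Product: 3 1,2,4-trimethoxy-5-(1,1,3,3-tetramethoxypropan-2-yl)benzene
Conditions: HC(OMe)3 (excess), BF3·OEt2 (5 mol %), CH2Cl2, −20 to 0 °C
Reagents that add atoms: trimethyl orthoformate, COC(OC)OC
Why: This is a Lewis-acid-catalysed orthoester–enol ether condensation (Müller-Cunradi–Pieroh type), in which the dimethoxycarbenium ion attacks the aryl-bearing β-carbon of the enol ether, by far the most nucleophilic site, and methoxide return caps the oxocarbenium ion as the second acetal.

Step 3
Reactants: 3 1,2,4-trimethoxy-5-(1,1,3,3-tetramethoxypropan-2-yl)benzene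
Product: 4 3-methoxy-2-(2,4,5-trimethoxyphenyl)prop-2-enal (alkene geometry neither controlled nor needed)
Conditions: H2O (1.1 equiv), p-TsOH·H2O (2 mol %), THF, 40 °C
Reagents that add atoms: water, O
Why: Controlled acetal hydrolysis followed by β-elimination of methanol is the standard passage from a 1,1,3,3-tetraalkoxypropane to a 3-alkoxyacrolein; limiting the water should stop it at the conjugated vinylogous ester, and the two acetal groups of 3 are equivalent, so no site selectivity is required.

Step 4
Reactants: 4 3-methoxy-2-(2,4,5-trimethoxyphenyl)prop-2-enal; 5 2-methoxy-1,4-benzoquinone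
Product: 8 6-hydroxy-7-methoxy-3-(2,4,5-trimethoxyphenyl)-4H-chromen-4-one, via acylhydroquinone 6 (not isolated), via 2-methoxyisoflavanone 7 (not isolated)
Conditions: 5 (1.5 equiv, in portions), 440 nm LEDs, degassed PhCF3, 20–25 °C; then p-TsOH·H2O (10 mol %), 60 °C
Reagents that add atoms: none
Why: Proposed new method: visible light excites only quinone 5, whose triplet removes the formyl hydrogen of 4 (direct hydrogen-atom transfer, or electron transfer from the trimethoxyphenyl ring followed by proton transfer inside the ion pair), and the resulting nucleophilic acyl σ-radical, which sits on an sp2 carbon and so cannot lose CO as the arylacetyl radical of the saturated aldehyde would, adds to ground-state 5; hydrogen return from the semiquinone and enolisation then give acylhydroquinone 6. The closest known reaction type is the photo-Friedel–Crafts acylation of 1,4-quinones with aldehydes, which accepts enals and polymethoxylated aromatic aldehydes but has not been run with a 3-alkoxyacrolein or coupled to a chromone ring closure. Ring C closes by 6-endo-trig oxa-Michael addition of the chelated 2-OH of 6 (the former C4 carbonyl oxygen of 5) to the acid-activated β-methoxyenone to give 7, and loss of methanol, the same terminal event as in isoflavone syntheses from α-formyldeoxybenzoins, gives the aromatic pyranone. No stereocentre remains, because C2 and C3 of 7 are both flattened in the elimination. The step needs attack at quinone C5 rather than C6 or C3, and the substrate secures this: the 2-OMe group ties up C4=O as a vinylogous ester, so C5, the β-carbon of the unperturbed C1=O enone, is the most electrophilic position (the one also taken by polar nucleophiles), and the adduct is an aryloxyl radical stabilised by the ortho-methoxy group, which places 6-OH beside 7-OMe. It also needs abstraction of the formyl C–H, the weakest C–H bond of 4, in preference to the OCH3 hydrogens, and C- over O-acylation, which is favoured when the acyl radical leaves the solvent cage and meets an excess of ground-state quinone.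

**Compound list**
1 | 2,4,5-trimethoxybenzaldehyde | O=Cc1cc(OC)c(OC)cc1OC | starting material
2 | 1,2,4-trimethoxy-5-(2-methoxyethenyl)benzene (E/Z mixture) | COC=Cc1cc(OC)c(OC)cc1OC | intermediate
3 | 1,2,4-trimethoxy-5-(1,1,3,3-tetramethoxypropan-2-yl)benzene | COC(OC)C(C(OC)OC)c1cc(OC)c(OC)cc1OC | intermediate
4 | 3-methoxy-2-(2,4,5-trimethoxyphenyl)prop-2-enal (E/Z not defined) | COC=C(C=O)c1cc(OC)c(OC)cc1OC | intermediate
5 | 2-methoxy-1,4-benzoquinone | COC1=CC(=O)C=CC1=O | starting material
6 | 1-(2,5-dihydroxy-4-methoxyphenyl)-3-methoxy-2-(2,4,5-trimethoxyphenyl)prop-2-en-1-one (not isolated) | COC=C(C(=O)c1cc(O)c(OC)cc1O)c1cc(OC)c(OC)cc1OC | intermediate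
7 | 6-hydroxy-2,7-dimethoxy-3-(2,4,5-trimethoxyphenyl)chroman-4-one (racemic diastereomer mixture, not isolated) | COC1Oc2cc(OC)c(O)cc2C(=O)C1c1cc(OC)c(OC)cc1OC | intermediate
8 | 6-hydroxy-7-methoxy-3-(2,4,5-trimethoxyphenyl)-4H-chromen-4-one | COc1cc2occ(-c3cc(OC)c(OC)cc3OC)c(=O)c2cc1O | target

Total step count: 4. Longest linear sequence: 4 (1 → 2 → 3 → 4 → 8); quinone 5 enters as purchased.

**Steps most likely to fail**

1. Step 4 (Proposed new method).
   - What may go wrong:
     - unproductive quenching of the quinone triplet by electron transfer from the electron-rich aryl ring followed by back-transfer;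
     - slow hydrogen abstraction, because the methoxy group lowers the n,π* character of the triplet;
     - [2+2] or Paternò–Büchi cycloaddition across the enol-ether double bond;
     - in-cage O-acylation;
     - leakage of the radical addition to quinone C6;
     - progressive inhibition by the phenolic products.
   - Fallback: this uses known chemistry, sets out from 2 and 5, and comes back at 8. Enol ether 2 is hydrolysed with aqueous HCl in THF to 2,4,5-trimethoxyphenylacetaldehyde F1. A Pinnick oxidation (NaClO2, NaH2PO4, 2-methyl-2-butene) takes this to 2,4,5-trimethoxyphenylacetic acid F2. Quinone 5 is reduced with aqueous Na2S2O4 to 2-methoxyhydroquinone F3. F2 and F3 are joined in BF3·OEt2 at 80 °C (Friedel–Crafts acylation para to OMe and ortho to OH) to give the deoxybenzoin 1-(2,5-dihydroxy-4-methoxyphenyl)-2-(2,4,5-trimethoxyphenyl)ethanone F4. The missing C2 is then inserted with DMF, BF3·OEt2 and MsCl (Vilsmeier-type formylation with spontaneous cyclisation) to give 8.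

2. Step 2.
   - What may go wrong: cationic oligomerisation of the very electron-rich β-methoxystyrene under the Lewis acid, or electrophilic attack of the carbenium ion on the aromatic ring.
   - Fallback: this sets out from 2 and comes back at 4, bypassing 3. The C1 unit is delivered at the iminium level instead of the acetal level. Vilsmeier–Haack formylation of 2 (POCl3, DMF, 0 to 60 °C, then aqueous K2CO3) should give 3-(dimethylamino)-2-(2,4,5-trimethoxyphenyl)prop-2-enal F5. Hot aqueous NaOH followed by acidification gives 2-(2,4,5-trimethoxyphenyl)malondialdehyde F6 in its enol form. O-methylation with HC(OMe)3 in MeOH and catalytic p-TsOH then gives 4.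

3. Step 3.
   - What may go wrong: overshoot of the hydrolysis with additional loss of the enol-ether methyl group, or incomplete elimination that leaves a mixture of partly hydrolysed species.
   - Fallback: this sets out from 3 and comes back at 4. The order of events is reversed and water is excluded. Acid-catalysed elimination (catalytic KHSO4, 120 °C, reduced pressure, methanol removed) gives 1,2,4-trimethoxy-5-(1,3,3-trimethoxyprop-1-en-2-yl)benzene F7. Its remaining acetal is then exchanged with dry acetone (PPTS, rt). This releases the aldehyde of 4 with no water present to cleave the vinylogous ester.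

**Further compounds**
F1 | step 4 | 2,4,5-trimethoxyphenylacetaldehyde | O=CCc1cc(OC)c(OC)cc1OC
F2 | step 4 | 2,4,5-trimethoxyphenylacetic acid | OC(=O)Cc1cc(OC)c(OC)cc1OC
F3 | step 4 | 2-methoxyhydroquinone | COc1cc(O)ccc1O
F4 | step 4 | 1-(2,5-dihydroxy-4-methoxyphenyl)-2-(2,4,5-trimethoxyphenyl)ethanone | COc1cc(O)c(C(=O)Cc2cc(OC)c(OC)cc2OC)cc1O
F5 | step 2 | 3-(dimethylamino)-2-(2,4,5-trimethoxyphenyl)prop-2-enal | CN(C)C=C(C=O)c1cc(OC)c(OC)cc1OC
F6 | step 2 | 2-(2,4,5-trimethoxyphenyl)malondialdehyde (enol form) | OC=C(C=O)c1cc(OC)c(OC)cc1OC
F7 | step 3 | 1,2,4-trimethoxy-5-(1,3,3-trimethoxyprop-1-en-2-yl)benzene | COC=C(C(OC)OC)c1cc(OC)c(OC)cc1OC
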